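**Plan**

- Retrosynthesis cuts C1'–C2' and the C3'–CH3 bond first. The (E)-C2'=C3' alkene lies one methylene (C1') away from C3 of quinone ring B, so C1' can be the chloromethyl carbon of quinone 8, and C2'=C3' with its methyl can arise by methylmetalation of terminal alkyne 20.
- Alkyne 20 is cut at C4'–C5' (propargylation of geranylfarnesyl bromide) and at C12'–C13' (sulfone alkylation joining a farnesyl and a geranyl unit).
- Quinone 8 is cut at C3–C1' (chloromethylation) and at C4a–C5/C8–C8a (Diels–Alder of 2-bromo-6-methylbenzoquinone with (E)-piperylene).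
- Forward: ring B comes from the bromocresol, ring A is annulated and aromatised, the C25 chain is assembled, brominated and propargylated, and chain and core are joined in the last step, where no ring forms.
- There is no stereocentre. E at C6', C14' and C18' is carried over from geranyl acetate and farnesol, E at C10' comes from the selenium dioxide oxidation, and E at C2' from syn methylalumination followed by a stereoretentive nickel coupling.

Key step: step 13

Remark: chain carbons are numbered C1' (on C3 of ring B) to C24'; ring A is the benzo ring with the C8 methyl and ring B the quinone ring; geranyl acetate is used as the purchasable form of geraniol; compounds 4, 5, 15, 16 and 17 are racemic and their stereocentres are erased in the following operation.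

**Route**

Step 1
Reactants: 1 2,4-dibromo-6-methylphenol
Product: 2 2-bromo-6-methyl-1,4-benzoquinone
Conditions: CrO3, AcOH/H2O, 60 °C
Reagents that add atoms: chromium trioxide, O=[Cr](=O)=O (as aqueous chromic acid it delivers the new C4 oxygen)
Why: Chromic acid oxidation of a para-bromophenol to the para-quinone, in which the oxidised ring takes up oxygen at C4 and expels the C4 bromine as bromide, while the C2 bromine and the C6 methyl stay in place.

Step 2
Reactants: 2 2-bromo-6-methyl-1,4-benzoquinone; 3 (E)-penta-1,3-diene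
Product: 4 8a-bromo-2,8-dimethyl-4a,5,8,8a-tetrahydronaphthalene-1,4-dione (racemic, cis-fused, C8 methyl trans to bromine)
Conditions: PhMe, 40 °C, sealed tube, dark (3 in excess)
Reagents that add atoms: none
Why: Diels–Alder reaction at the bromine-bearing C2=C3 bond of 2, the more electron-poor dienophile; because bromine and the C6 methyl both weaken the C4 carbonyl as an activator, C3 is the β carbon of the stronger C1 carbonyl and takes the unsubstituted diene terminus, so the diene methyl ends up next to the C–Br carbon (future C8, peri to C1=O), and the endo cis adduct has three stereocentres that step 3 erases.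

Step 3
Reactants: 4 8a-bromo-2,8-dimethyl-4a,5,8,8a-tetrahydronaphthalene-1,4-dione
Product: 7 2,8-dimethyl-1,4-naphthoquinone, via dihydroquinone 5 (not isolated), via naphthalenediol 6 (not isolated)
Conditions: Et3N, CH2Cl2, 0 °C to rt; then MnO2, rt
Reagents that add atoms: none
Why: Triethylamine removes HBr by E1cB elimination across C4a–C8a, the resulting 5,8-dihydroquinone 5 tautomerises under base to the aromatic diol 6 (isoaromatisation), and MnO2 oxidises this hydroquinone to the quinone.

Step 4
Reactants: 7 2,8-dimethyl-1,4-naphthoquinone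
Product: 8 2-(chloromethyl)-3,5-dimethyl-1,4-naphthoquinone (3-chloromethyl-2,8-dimethyl in the numbering of the target)
Conditions: 37% aq. HCHO, HCl (g), AcOH, rt
Reagents that add atoms: formaldehyde, C=O; hydrogen chloride, Cl
Why: Chloromethylation of a quinone C–H with formaldehyde and HCl, a reaction type established for 2-methyl-1,4-naphthoquinone, can only occur at C3 of ring B, the sole unsubstituted quinone carbon, since ring A is deactivated by both carbonyls.

Step 5
Reactants: 9 (2E,6E)-farnesol
Product: 10 (2E,6E)-farnesyl bromide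
Conditions: PBr3, Et2O, 0 °C
Reagents that add atoms: phosphorus tribromide, BrP(Br)Br
Why: Bromination of a primary allylic alcohol through its phosphite ester by SN2 displacement, which at 0 °C should keep the C2=C3 geometry and avoid allylic transposition.

Step 6
Reactants: 10 (2E,6E)-farnesyl bromide
Product: 11 (2E,6E)-farnesyl phenyl sulfone
Conditions: PhSO2Na, DMF, rt
Reagents that add atoms: sodium benzenesulfinate, [Na+].[O-]S(=O)c1ccccc1
Why: SN2 S-alkylation of the sulfinate anion at the primary allylic carbon gives the sulfone with the alkene geometry unchanged.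

Step 7
Reactants: 12 geranyl acetate
Product: 13 (2E,6E)-8-hydroxy-3,7-dimethylocta-2,6-dien-1-yl acetate
Conditions: SeO2 (cat.), t-BuOOH, salicylic acid (cat.), CH2Cl2, rt
Reagents that add atoms: tert-butyl hydroperoxide, CC(C)(C)OO (terminal oxidant; its oxygen reaches C8 through the SeO2 catalyst)
Why: Selenium dioxide allylic oxidation (Riley type, catalytic in SeO2) proceeds by ene reaction and [2,3]-sigmatropic shift at the electron-richer terminal alkene, the C2=C3 alkene being deactivated by the allylic acetate, and attacks the methyl trans to the chain, which sets E geometry at C6=C7.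

Step 8
Reactants: 13 (2E,6E)-8-hydroxy-3,7-dimethylocta-2,6-dien-1-yl acetate
Product: 14 (2E,6E)-8-bromo-3,7-dimethylocta-2,6-dien-1-yl acetate
Conditions: CBr4, PPh3, CH2Cl2, 0 °C
Reagents that add atoms: carbon tetrabromide, BrC(Br)(Br)Br
Why: Appel bromination converts the primary allylic alcohol into the bromide under neutral conditions that leave the acetate and both alkenes untouched.

Step 9
Reactants: 11 (2E,6E)-farnesyl phenyl sulfone; 14 (2E,6E)-8-bromo-3,7-dimethylocta-2,6-dien-1-yl acetate
Product: 16 (2E,6E,10E,14E)-3,7,11,15,19-pentamethyl-9-(phenylsulfonyl)icosa-2,6,10,14,18-pentaen-1-yl acetate (racemic at C9), via lithiated sulfone 15 (not isolated)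
Conditions: n-BuLi, THF, −78 °C; then 14, −78 to −40 °C
Reagents that add atoms: none
Why: Julia-type alkylation of a sulfone-stabilised allylic carbanion, which reacts at its α carbon by SN2 with the primary allylic bromide faster at −78 °C than it attacks the acetate, forms the C12'–C13' bond of the chain.

Step 10
Reactants: 16 (2E,6E,10E,14E)-3,7,11,15,19-pentamethyl-9-(phenylsulfonyl)icosa-2,6,10,14,18-pentaen-1-yl acetate
Product: 18 (2E,6E,10E,14E)-geranylfarnesol, via lithium alkoxide 17 (not isolated)
Conditions: LiBHEt3 (excess), THF, −78 to 0 °C; then PdCl2(dppp) (cat.), 0 °C to rt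
Reagents that add atoms: none
Why: Hydride first cleaves the acetate to the alkoxide, so that no allyl complex can form at C1, and palladium-catalysed reductive desulfonylation then ionises the allylic sulfone at zerovalent palladium and delivers hydride to the less substituted terminus C9, keeping C10=C11 in place and E.

Step 11
Reactants: 18 (2E,6E,10E,14E)-geranylfarnesol
Product: 19 (2E,6E,10E,14E)-geranylfarnesyl bromide
Conditions: PBr3, Et2O, 0 °C
Reagents that add atoms: phosphorus tribromide, BrP(Br)Br
Why: The same SN2 bromination of a primary allylic alcohol as in step 5, without allylic transposition.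

Step 12
Reactants: 19 (2E,6E,10E,14E)-geranylfarnesyl bromide
Product: 20 (5E,9E,13E,17E)-6,10,14,18,22-pentamethyltricosa-5,9,13,17,21-pentaen-1-yne
Conditions: propyne, n-BuLi (2 equiv), TMEDA, Et2O/hexane, −78 °C to rt; then 19, −78 °C to rt; H2O
Reagents that add atoms: propyne, CC#C
Why: 1,3-Dilithiopropyne is alkylated at its propargylic sp3 carbon by SN2 displacement of primary allylic bromides (a propargylation established for geranyl bromide), and water protonates the remaining acetylide to the terminal alkyne.

Step 13
Reactants: 8 2-(chloromethyl)-3,5-dimethyl-1,4-naphthoquinone; 20 (5E,9E,13E,17E)-6,10,14,18,22-pentamethyltricosa-5,9,13,17,21-pentaen-1-yne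
Product: 22 2,8-dimethyl-3-(all-E-hexaprenyl)-1,4-naphthoquinone (target), via alkenylalane 21 (not isolated)
Conditions: Me3Al (2 equiv), Cp2ZrCl2 (cat.), ClCH2CH2Cl, 0 °C to rt; volatiles removed, hexane, filtered; then 8, NiCl2(PPh3)2/n-BuLi (1:2, cat.), THF, −20 °C to rt
Reagents that add atoms: trimethylaluminium, C[Al](C)C
Why: A methylzirconium species formed from Me3Al and Cp2ZrCl2 adds syn across the terminal alkyne of 20, methyl to the internal carbon C3' and metal to the terminal carbon C2', and exchange with aluminium releases (E)-alkenylalane 21 (zirconium-catalysed methylalumination, the Negishi carboalumination), while the trisubstituted alkenes of the chain do not react. Zerovalent nickel, generated from NiCl2(PPh3)2 and n-BuLi, then inserts into the C1'–Cl bond of 8, the alkenyl group passes from aluminium to nickel with retention of geometry, and reductive elimination forms C1'–C2'; the closest known reaction type is the nickel-catalysed coupling of alkenylalanes with benzylic chlorides, chloromethyl quinones included. No ring is closed and no stereocentre is created; the one new stereochemical element, E geometry at C2'=C3', is fixed by the syn addition and is not touched afterwards. The step needs methyl delivery to C3' only, bond formation at C1' without allylic transposition or E/Z scrambling, and no attack on the C1 and C4 carbonyls of ring B. These are secured by the terminal alkyne, which sends aluminium to the unhindered carbon, by C1' having no β-hydrogen and never becoming an allyl cation, and by the low nucleophilicity of the alkenylalane in THF once excess Me3Al has been removed, so that it reacts at nickel before it can add to the quinone.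

**Compound list**

1 | 2,4-dibromo-6-methylphenol | Cc1cc(Br)cc(Br)c1O | starting material
2 | 2-bromo-6-methyl-1,4-benzoquinone | CC1=CC(=O)C=C(Br)C1=O | intermediate
3 | (E)-penta-1,3-diene | C/C=C/C=C | starting material
4 | 8a-bromo-2,8-dimethyl-4a,5,8,8a-tetrahydronaphthalene-1,4-dione (racemic; cis ring fusion, C8 methyl trans to Br; one enantiomer drawn) | CC1=CC(=O)[C@@H]2CC=C[C@H](C)[C@]2(Br)C1=O | intermediate
5 | 2,8-dimethyl-5,8-dihydronaphthalene-1,4-dione (racemic at C8) | CC1=CC(=O)C2=C(C(C)C=CC2)C1=O | intermediate (not isolated)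
6 | 2,8-dimethylnaphthalene-1,4-diol | Cc1cc(O)c2cccc(C)c2c1O | intermediate (not isolated)
7 | 2,8-dimethyl-1,4-naphthoquinone | CC1=CC(=O)c2cccc(C)c2C1=O | intermediate
8 | 2-(chloromethyl)-3,5-dimethyl-1,4-naphthoquinone | ClCC1=C(C)C(=O)c2c(C)cccc2C1=O | intermediate
9 | (2E,6E)-farnesol | CC(C)=CCC/C(C)=C/CC/C(C)=C/CO | starting material
10 | (2E,6E)-farnesyl bromide | CC(C)=CCC/C(C)=C/CC/C(C)=C/CBr | intermediate
11 | (2E,6E)-farnesyl phenyl sulfone | CC(C)=CCC/C(C)=C/CC/C(C)=C/CS(=O)(=O)c1ccccc1 | intermediate
12 | geranyl acetate, (2E)-3,7-dimethylocta-2,6-dien-1-yl acetate | CC(C)=CCC/C(C)=C/COC(C)=O | starting material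
13 | (2E,6E)-8-hydroxy-3,7-dimethylocta-2,6-dien-1-yl acetate | OC/C(C)=C/CC/C(C)=C/COC(C)=O | intermediate
14 | (2E,6E)-8-bromo-3,7-dimethylocta-2,6-dien-1-yl acetate | BrC/C(C)=C/CC/C(C)=C/COC(C)=O | intermediate
15 | [(2E,6E)-3,7,11-trimethyl-1-(phenylsulfonyl)dodeca-2,6,10-trien-1-yl]lithium | CC(C)=CCC/C(C)=C/CC/C(C)=C/C([Li])S(=O)(=O)c1ccccc1 | intermediate (not isolated)
16 | (2E,6E,10E,14E)-3,7,11,15,19-pentamethyl-9-(phenylsulfonyl)icosa-2,6,10,14,18-pentaen-1-yl acetate (racemic at C9) | CC(C)=CCC/C(C)=C/CC/C(C)=C/C(C/C(C)=C/CC/C(C)=C/COC(C)=O)S(=O)(=O)c1ccccc1 | intermediate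
17 | lithium (2E,6E,10E,14E)-3,7,11,15,19-pentamethyl-9-(phenylsulfonyl)icosa-2,6,10,14,18-pentaen-1-olate (racemic at C9) | CC(C)=CCC/C(C)=C/CC/C(C)=C/C(C/C(C)=C/CC/C(C)=C/CO[Li])S(=O)(=O)c1ccccc1 | intermediate (not isolated)
18 | (2E,6E,10E,14E)-3,7,11,15,19-pentamethylicosa-2,6,10,14,18-pentaen-1-ol (geranylfarnesol) | CC(C)=CCC/C(C)=C/CC/C(C)=C/CC/C(C)=C/CC/C(C)=C/CO | intermediate
19 | (2E,6E,10E,14E)-1-bromo-3,7,11,15,19-pentamethylicosa-2,6,10,14,18-pentaene (geranylfarnesyl bromide) | CC(C)=CCC/C(C)=C/CC/C(C)=C/CC/C(C)=C/CC/C(C)=C/CBr | intermediate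
20 | (5E,9E,13E,17E)-6,10,14,18,22-pentamethyltricosa-5,9,13,17,21-pentaen-1-yne | CC(C)=CCC/C(C)=C/CC/C(C)=C/CC/C(C)=C/CC/C(C)=C/CCC#C | intermediate
21 | dimethyl[(1E,5E,9E,13E,17E)-2,6,10,14,18,22-hexamethyltricosa-1,5,9,13,17,21-hexaen-1-yl]alane | CC(C)=CCC/C(C)=C/CC/C(C)=C/CC/C(C)=C/CC/C(C)=C/CC/C(C)=C/[Al](C)C | intermediate (not isolated)
22 | 2,8-dimethyl-3-[(2E,6E,10E,14E,18E)-3,7,11,15,19,23-hexamethyltetracosa-2,6,10,14,18,22-hexaen-1-yl]naphthalene-1,4-dione | CC(C)=CCC/C(C)=C/CC/C(C)=C/CC/C(C)=C/CC/C(C)=C/CC/C(C)=C/CC1=C(C)C(=O)c2c(C)cccc2C1=O | target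

**Step count and risks**

Total step count: 13. Longest linear sequence: 7 steps (5, 6, 9, 10, 11, 12, 13 from farnesol, or 7, 8, 9, 10, 11, 12, 13 from geranyl acetate); the quinone branch has 5 steps (1 to 4, then 13).

Steps most likely to fail:

1. Step 13. The quinone may be reduced to the hydroquinone by the electron-rich nickel/alane system, or a ring B carbonyl may be attacked before oxidative addition at C1'–Cl; the minor regioisomeric alane from imperfect methylalumination would also be carried into the product. The fallback sets out from 20 and comes back at 22. Alkyne 20 is methylaluminated as in step 13 and alane 21 is quenched with I2 to give (1E,5E,9E,13E,17E)-1-iodo-2,6,10,14,18,22-hexamethyltricosa-1,5,9,13,17,21-hexaene F1, which can be freed from regioisomer by chromatography. Iodine–lithium exchange (t-BuLi, Et2O, −78 °C) gives the alkenyllithium F2, and Bu3SnCl converts it into the tributyl(alkenyl)stannane F3. A Stille coupling of F3 with 8 (Pd2(dba)3, AsPh3, THF, 50 °C) should then form C1'–C2' under neutral, non-reducing conditions with retention of geometry and give 22.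

2. Step 4. Hydrogen chloride may add to the quinone, or the first-formed hydroxymethyl or chloromethyl product may condense with a second quinone, so that conversion stalls or oligomers form. The fallback sets out from 7 and comes back at 8. Quinone 7 is reduced with Na2S2O4 to diol 6 and methylated (Me2SO4, KOH) to 1,4-dimethoxy-2,8-dimethylnaphthalene F4. Blanc chloromethylation ((CH2O)n, HCl, AcOH) at C3, the only free position of the dimethoxy-substituted ring, gives 2-(chloromethyl)-1,4-dimethoxy-3,5-dimethylnaphthalene F5. Oxidative demethylation with (NH4)2Ce(NO3)6 in MeCN/H2O at 0 °C returns 8.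

3. Step 10. Hydride may be delivered to the tertiary terminus C11 of the allylpalladium intermediate, which moves the alkene out of position, or the allyl complex may equilibrate and erode E purity at C10=C11; incomplete acetate cleavage before the catalyst is added would also allow deoxygenation at C1. The fallback sets out from 10 and comes back at 18, replacing steps 6 to 10 by chain growth one prenyl unit at a time through alkyne methylalumination. Bromide 10 is propargylated with 1,3-dilithiopropyne as in step 12 to give (5E,9E)-6,10,14-trimethylpentadeca-5,9,13-trien-1-yne F6. Methylalumination (Me3Al, Cp2ZrCl2 cat.) gives the alkenylalane F7, n-BuLi converts it into the lithium alkenylaluminate F8, and (CH2O)n then gives (2E,6E,10E)-geranylgeraniol F9. PBr3 gives (2E,6E,10E)-geranylgeranyl bromide F10, and a second propargylation gives (5E,9E,13E)-6,10,14,18-tetramethylnonadeca-5,9,13,17-tetraen-1-yne F11. The same methylalumination, through the alkenylalane F12 and the lithium alkenylaluminate F13, followed by (CH2O)n, gives 18.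

Further compounds
F1 | step 13 | (1E,5E,9E,13E,17E)-1-iodo-2,6,10,14,18,22-hexamethyltricosa-1,5,9,13,17,21-hexaene | CC(C)=CCC/C(C)=C/CC/C(C)=C/CC/C(C)=C/CC/C(C)=C/CC/C(C)=C/I
F2 | step 13 | [(1E,5E,9E,13E,17E)-2,6,10,14,18,22-hexamethyltricosa-1,5,9,13,17,21-hexaen-1-yl]lithium | CC(C)=CCC/C(C)=C/CC/C(C)=C/CC/C(C)=C/CC/C(C)=C/CC/C(C)=C/[Li]
F3 | step 13 | tributyl[(1E,5E,9E,13E,17E)-2,6,10,14,18,22-hexamethyltricosa-1,5,9,13,17,21-hexaen-1-yl]stannane | CC(C)=CCC/C(C)=C/CC/C(C)=C/CC/C(C)=C/CC/C(C)=C/CC/C(C)=C/[Sn](CCCC)(CCCC)CCCC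
F4 | step 4 | 1,4-dimethoxy-2,8-dimethylnaphthalene | COc1c(C)cc(OC)c2cccc(C)c12
F5 | step 4 | 2-(chloromethyl)-1,4-dimethoxy-3,5-dimethylnaphthalene | COc1c(C)c(CCl)c(OC)c2cccc(C)c12
F6 | step 10 | (5E,9E)-6,10,14-trimethylpentadeca-5,9,13-trien-1-yne | CC(C)=CCC/C(C)=C/CC/C(C)=C/CCC#C
F7 | step 10 | dimethyl[(1E,5E,9E)-2,6,10,14-tetramethylpentadeca-1,5,9,13-tetraen-1-yl]alane | CC(C)=CCC/C(C)=C/CC/C(C)=C/CC/C(C)=C/[Al](C)C
F8 | step 10 | lithium butyl(dimethyl)[(1E,5E,9E)-2,6,10,14-tetramethylpentadeca-1,5,9,13-tetraen-1-yl]aluminate | CC(C)=CCC/C(C)=C/CC/C(C)=C/CC/C(C)=C/[Al-](C)(C)CCCC.[Li+]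
F9 | step 10 | (2E,6E,10E)-geranylgeraniol | CC(C)=CCC/C(C)=C/CC/C(C)=C/CC/C(C)=C/CO
F10 | step 10 | (2E,6E,10E)-geranylgeranyl bromide | CC(C)=CCC/C(C)=C/CC/C(C)=C/CC/C(C)=C/CBr
F11 | step 10 | (5E,9E,13E)-6,10,14,18-tetramethylnonadeca-5,9,13,17-tetraen-1-yne | CC(C)=CCC/C(C)=C/CC/C(C)=C/CC/C(C)=C/CCC#C
F12 | step 10 | dimethyl[(1E,5E,9E,13E)-2,6,10,14,18-pentamethylnonadeca-1,5,9,13,17-pentaen-1-yl]alane | CC(C)=CCC/C(C)=C/CC/C(C)=C/CC/C(C)=C/CC/C(C)=C/[Al](C)C
F13 | step 10 | lithium butyl(dimethyl)[(1E,5E,9E,13E)-2,6,10,14,18-pentamethylnonadeca-1,5,9,13,17-pentaen-1-yl]aluminate | CC(C)=CCC/C(C)=C/CC/C(C)=C/CC/C(C)=C/CC/C(C)=C/[Al-](C)(C)CCCC.[Li+]
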